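**Assumption:** labdane numbering (C1–C20) is used for atom labels in the explanations; tulipalin B (either enantiomer or racemate) and N-ethyl-N-nitrosourea are taken as purchasable.

**Retrosynthetic overview**
1. The C9 carbinol and the butenolide side chain are disconnected together (C9–O and C11–C12) to the 9(11)-exocyclic methylene decalin acetate, water and tulipalin B (palladium-catalysed hydroxy-allylation, attached last).
2. The methylene acetate comes from a Peterson adduct of the C9 ketone, which masks the alkene while the 5,6-olefin is hydroborated (sets C5–H and C6–O).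
3. The 4,4-dimethyl-Δ5 ketone comes from deconjugative gem-dimethylation and Wolff–Kishner removal of C3=O in an 8-methyl Wieland–Miescher-type enedione.
4. The enedione comes from a one-carbon ring expansion of the (S)-Hajos–Parrish ketone with diazoethane (1,2-shift of the ring CH2), which turns the cyclopentanone into ring B and brings in C8 with its methyl.
5. Ring order: purchased five-membered ring, then ring A by proline aldol, then ring B by expansion, then the butenolide.

**Route**

Step 1
Reactants: 1 2-methylcyclopentane-1,3-dione; 2 but-3-en-2-one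
Product: 3 2-methyl-2-(3-oxobutyl)cyclopentane-1,3-dione
Conditions: H2O, AcOH (cat.), 70 °C
Reagents that add atoms: none
Why: Michael addition of the acidic 1,3-dione to the enone; no stereocenter is formed.

Step 2
Reactants: 3 2-methyl-2-(3-oxobutyl)cyclopentane-1,3-dione
Product: 5 (S)-7a-methyl-2,3,7,7a-tetrahydro-1H-indene-1,5(6H)-dione, via bicyclic ketol 4 (not isolated)
Conditions: (S)-proline (3 mol %), DMF, 20 °C; then H2SO4 (cat.), 95 °C
Reagents that add atoms: none
Why: Hajos–Parrish–Eder–Sauer–Wiechert reaction, in which the proline enamine aldol desymmetrises the dione and sets the quaternary carbon (future C10) as S before acid dehydration to the enone.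

Step 3
Reactants: 5 (S)-7a-methyl-2,3,7,7a-tetrahydro-1H-indene-1,5(6H)-dione; 6 N-ethyl-N-nitrosourea
Product: 8 (2R,8aS)-2,8a-dimethyl-3,4,8,8a-tetrahydronaphthalene-1,6(2H,7H)-dione, via diazoethane 7 (not isolated)
Conditions: 6, KOH, Et2O–H2O, 0 °C (ethereal 7, dried over KOH); then 5, Sc(OTf)3 (10 mol %), CH2Cl2, −78 °C; then Et3N, MeOH, 20 °C
Reagents that add atoms: none
Why: Lewis-acid-catalysed diazoalkane homologation (Tiffeneau–Demjanov-type 1,2-shift), in which diazoethane adds to the activated cyclopentanone and the less substituted ring CH2 migrates with loss of N2 (as in D-homoannulation of 17-keto steroids) while the β,β-disubstituted enone stays inert; the new C2 (C8) centre equilibrates to the equatorial methyl (2R), which avoids a 1,3-diaxial clash with the angular methyl.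

Step 4
Reactants: 8 (2R,8aS)-2,8a-dimethyl-3,4,8,8a-tetrahydronaphthalene-1,6(2H,7H)-dione
Product: 9 (2R,8aS)-2,5,5,8a-tetramethyl-3,7,8,8a-tetrahydronaphthalene-1,6(2H,5H)-dione
Conditions: KOtBu (2.2 equiv), MeI (5 equiv), t-BuOH–THF, 0 to 20 °C
Reagents that add atoms: iodomethane, CI
Why: Deconjugative α,α-dimethylation of the extended potassium dienolate installs the C4 gem-dimethyl group and moves the double bond to C5=C6, while the saturated ketone, flanked by a quaternary and a tertiary carbon, enolises and alkylates far more slowly.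

Step 5
Reactants: 9 (2R,8aS)-2,5,5,8a-tetramethyl-3,7,8,8a-tetrahydronaphthalene-1,6(2H,5H)-dione
Product: 10 (2R,8aS)-2,5,5,8a-tetramethyl-3,5,6,7,8,8a-hexahydronaphthalen-1(2H)-one
Conditions: N2H4·H2O (1.5 equiv), KOH, diethylene glycol, 120 °C, then 200 °C
Reagents that add atoms: none
Why: Wolff–Kishner reduction (Huang-Minlon procedure) removes the C3 ketone through its hydrazone, which forms selectively because the C9 ketone is doubly α-branched; the hot base also holds C8 in the equatorial (2R) configuration.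

Step 6
Reactants: 10 (2R,8aS)-2,5,5,8a-tetramethyl-3,5,6,7,8,8a-hexahydronaphthalen-1(2H)-one
Product: 11 (1S,2R,8aS)-2,5,5,8a-tetramethyl-1-[(trimethylsilyl)methyl]-1,2,3,5,6,7,8,8a-octahydronaphthalen-1-ol (major C1 epimer)
Conditions: Me3SiCH2Li, CeCl3, THF, −78 to 0 °C
Reagents that add atoms: (trimethylsilyl)methyllithium, [Li]C[Si](C)(C)C
Why: Cerium-mediated 1,2-addition (first half of a Peterson olefination) of a weakly basic organocerium to the hindered, enolisable ketone, mainly anti to the angular methyl; the carbinol configuration does not matter because step 8 destroys it, and the adduct both carries C11 and protects C9 from borane.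

Step 7
Reactants: 11 (1S,2R,8aS)-2,5,5,8a-tetramethyl-1-[(trimethylsilyl)methyl]-1,2,3,5,6,7,8,8a-octahydronaphthalen-1-ol
Product: 12 (1S,3R,4S,4aS,8aS)-3,4a,8,8-tetramethyl-4-[(trimethylsilyl)methyl]decahydronaphthalene-1,4-diol
Conditions: BH3·THF (4 equiv), THF, 0 to 40 °C; then NaOH, H2O2, 0 to 20 °C
Reagents that add atoms: hydrogen peroxide, OO
Why: Brown hydroboration–oxidation, with syn addition of H–B from the α-face (opposite the angular and 4β methyls) and boron on the less substituted C6, gives the trans ring fusion (5α-H) and the equatorial 6α-OH after oxidation with retention.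

Step 8
Reactants: 12 (1S,3R,4S,4aS,8aS)-3,4a,8,8-tetramethyl-4-[(trimethylsilyl)methyl]decahydronaphthalene-1,4-diol
Product: 14 (1S,3R,4aS,8aS)-3,4a,8,8-tetramethyl-4-methylidenedecahydronaphthalen-1-yl acetate, via hydroxy alkene 13 (not isolated)
Conditions: KH (2.2 equiv), THF, 0 to 50 °C; then Ac2O, 0 to 20 °C
Reagents that add atoms: acetic anhydride, CC(=O)OC(C)=O
Why: Base-induced Peterson syn-elimination of the tertiary potassium β-silyl alkoxide gives only the exocyclic C9=C11 alkene, and the remaining secondary alkoxide is acetylated in the same flask; no stereocenter is touched.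

Step 9
Reactants: 14 (1S,3R,4aS,8aS)-3,4a,8,8-tetramethyl-4-methylidenedecahydronaphthalen-1-yl acetate; 15 4-hydroxy-3-methylideneoxolan-2-one (tulipalin B)
Product: 16 (1S,3R,4R,4aS,8aS)-4-hydroxy-3,4a,8,8-tetramethyl-4-[2-(2-oxo-2,5-dihydrofuran-3-yl)ethyl]decahydronaphthalen-1-yl acetate (CNP0205088.2)
Conditions: PdCl2(MeCN)2 (10 mol %), LiCl (1 equiv), 1,4-benzoquinone (10 mol %), 15 (3 equiv), THF–H2O (4:1), 40 °C
Reagents that add atoms: water, O
Why: Proposed new method: a three-component hydroxy-allylation catalysed by divalent palladium, in which water attacks C9 of the palladium-bound exocyclic alkene in the Markovnikov sense from the α-face (axial, opposite the C10 methyl, setting 9α-OH) to give a neopentyl-type C11–Pd species that has no β-hydrogen, inserts the exo-methylene of 15 (C11–C12 bond) and is released by β-hydroxide elimination, which forms the butenolide C13=C14 bond and returns divalent palladium without an oxidant (chloride favours this over β-hydride loss, and the quinone only re-oxidises stray zerovalent palladium); the closest known reactions are the domino Wacker–Heck cyclisation of 1,1-disubstituted alkenes and oxypalladation/insertion/β-heteroatom-elimination cascades, both so far run with tethered oxygen nucleophiles.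

**Compound list**

1 | 2-methylcyclopentane-1,3-dione | CC1C(=O)CCC1=O | starting material
2 | but-3-en-2-one (methyl vinyl ketone) | CC(=O)C=C | starting material
3 | 2-methyl-2-(3-oxobutyl)cyclopentane-1,3-dione | CC(=O)CCC1(C)C(=O)CCC1=O | intermediate
4 | (3aS,7aS)-3a-hydroxy-7a-methylhexahydro-1H-indene-1,5(4H)-dione (bicyclic ketol) | C[C@]12CCC(=O)C[C@@]1(O)CCC2=O | intermediate (not isolated)
5 | (S)-7a-methyl-2,3,7,7a-tetrahydro-1H-indene-1,5(6H)-dione (Hajos–Parrish ketone) | C[C@]12CCC(=O)C=C1CCC2=O | intermediate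
6 | N-ethyl-N-nitrosourea | CCN(N=O)C(N)=O | starting material
7 | diazoethane | CC=[N+]=[N-] | intermediate (not isolated)
8 | (2R,8aS)-2,8a-dimethyl-3,4,8,8a-tetrahydronaphthalene-1,6(2H,7H)-dione | C[C@@H]1CCC2=CC(=O)CC[C@]2(C)C1=O | intermediate
9 | (2R,8aS)-2,5,5,8a-tetramethyl-3,7,8,8a-tetrahydronaphthalene-1,6(2H,5H)-dione | C[C@@H]1CC=C2C(C)(C)C(=O)CC[C@]2(C)C1=O | intermediate
10 | (2R,8aS)-2,5,5,8a-tetramethyl-3,5,6,7,8,8a-hexahydronaphthalen-1(2H)-one | C[C@@H]1CC=C2C(C)(C)CCC[C@]2(C)C1=O | intermediate
11 | (1S,2R,8aS)-2,5,5,8a-tetramethyl-1-[(trimethylsilyl)methyl]-1,2,3,5,6,7,8,8a-octahydronaphthalen-1-ol (major C1 epimer; the 1R epimer reacts the same way) | C[C@@H]1CC=C2C(C)(C)CCC[C@]2(C)[C@]1(O)C[Si](C)(C)C | intermediate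
12 | (1S,3R,4S,4aS,8aS)-3,4a,8,8-tetramethyl-4-[(trimethylsilyl)methyl]decahydronaphthalene-1,4-diol (major C4 epimer) | O[C@H]1C[C@@H](C)[C@@](O)(C[Si](C)(C)C)[C@@]2(C)CCCC(C)(C)[C@H]12 | intermediate
13 | (1S,3R,4aS,8aS)-3,4a,8,8-tetramethyl-4-methylidenedecahydronaphthalen-1-ol (hydroxy alkene, formed as its potassium alkoxide) | O[C@H]1C[C@@H](C)C(=C)[C@@]2(C)CCCC(C)(C)[C@H]12 | intermediate (not isolated)
14 | (1S,3R,4aS,8aS)-3,4a,8,8-tetramethyl-4-methylidenedecahydronaphthalen-1-yl acetate | CC(=O)O[C@H]1C[C@@H](C)C(=C)[C@@]2(C)CCCC(C)(C)[C@H]12 | intermediate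
15 | 4-hydroxy-3-methylideneoxolan-2-one (tulipalin B; its stereocenter is lost) | C=C1C(O)COC1=O | starting material
16 | (1S,3R,4R,4aS,8aS)-4-hydroxy-3,4a,8,8-tetramethyl-4-[2-(2-oxo-2,5-dihydrofuran-3-yl)ethyl]decahydronaphthalen-1-yl acetate; labdane descriptors 5S,6S,8R,9R,10S | CC(=O)O[C@H]1C[C@@H](C)[C@](O)(CCC2=CCOC2=O)[C@@]2(C)CCCC(C)(C)[C@H]12 | target

**Step count and risks**

Total steps: 9. Longest linear sequence: 9 steps (1 and 2 to 16).

Steps most likely to fail:

- **Step 9 (proposed new step).** The exocyclic alkene may isomerise to the tetrasubstituted 8,9-alkene or form an allyl–palladium species faster than water attack and insertion occur. The fallback uses known chemistry, sets out from 14 and comes back at 16. Hydroxymercuration of 14 with Hg(OAc)2 in THF–H2O puts water on C9 from the axial α-face and mercury on C11. Reduction of this organomercurial with NaBH4 in the presence of 15 (Giese reductive radical addition to the exo-methylene) gives (1S,3R,4R,4aS,8aS)-4-hydroxy-4-[2-(4-hydroxy-2-oxooxolan-3-yl)ethyl]-3,4a,8,8-tetramethyldecahydronaphthalen-1-yl acetate F1 as a mixture at the two lactone carbons. Mesylation and β-elimination (MsCl, Et3N, CH2Cl2, 0 to 20 °C) then give 16.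

- **Step 3.** Diazoethane may add sluggishly to the α-quaternary cyclopentanone or react elsewhere. The fallback sets out from 5 and comes back at 8. Ring expansion of 5 with ethyl diazoacetate and BF3·OEt2 (CH2Cl2, 0 °C; the ring CH2 migrates) gives the β-keto ester ethyl (8aS)-8a-methyl-1,6-dioxo-1,2,3,4,6,7,8,8a-octahydronaphthalene-2-carboxylate F2. C-methylation (K2CO3, MeI, acetone) gives ethyl (8aS)-2,8a-dimethyl-1,6-dioxo-1,2,3,4,6,7,8,8a-octahydronaphthalene-2-carboxylate F3. Krapcho dealkoxycarbonylation (LiCl, wet DMSO, 150 °C) then delivers 8 as the equatorial-methyl epimer.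

- **Step 4.** Methylation may also occur at C2 (C8) next to the saturated ketone, or over-alkylation may take place. The fallback sets out from 8 and comes back at 10. NaBH4 (EtOH, −20 °C) reduces the saturated ketone selectively to (4aS,5S,6R)-5-hydroxy-4a,6-dimethyl-4,4a,5,6,7,8-hexahydronaphthalen-2(3H)-one F4, which removes the competing enolisation site. KOtBu and MeI then give (4aS,5S,6R)-5-hydroxy-1,1,4a,6-tetramethyl-3,4,4a,5,6,7-hexahydronaphthalen-2(1H)-one F5. Wolff–Kishner reduction gives (1S,2R,8aS)-2,5,5,8a-tetramethyl-1,2,3,5,6,7,8,8a-octahydronaphthalen-1-ol F6. Dess–Martin oxidation returns 10.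

**Further compounds**

F1 | step 9 | (1S,3R,4R,4aS,8aS)-4-hydroxy-4-[2-(4-hydroxy-2-oxooxolan-3-yl)ethyl]-3,4a,8,8-tetramethyldecahydronaphthalen-1-yl acetate (mixture at the lactone carbons) | CC(=O)O[C@H]1C[C@@H](C)[C@](O)(CCC2C(O)COC2=O)[C@@]2(C)CCCC(C)(C)[C@H]12
F2 | step 3 | ethyl (8aS)-8a-methyl-1,6-dioxo-1,2,3,4,6,7,8,8a-octahydronaphthalene-2-carboxylate (C2 epimers) | CCOC(=O)C1CCC2=CC(=O)CC[C@]2(C)C1=O
F3 | step 3 | ethyl (8aS)-2,8a-dimethyl-1,6-dioxo-1,2,3,4,6,7,8,8a-octahydronaphthalene-2-carboxylate (C2 epimers) | CCOC(=O)C1(C)CCC2=CC(=O)CC[C@]2(C)C1=O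
F4 | step 4 | (4aS,5S,6R)-5-hydroxy-4a,6-dimethyl-4,4a,5,6,7,8-hexahydronaphthalen-2(3H)-one | C[C@@H]1CCC2=CC(=O)CC[C@]2(C)[C@H]1O
F5 | step 4 | (4aS,5S,6R)-5-hydroxy-1,1,4a,6-tetramethyl-3,4,4a,5,6,7-hexahydronaphthalen-2(1H)-one | C[C@@H]1CC=C2C(C)(C)C(=O)CC[C@]2(C)[C@H]1O
F6 | step 4 | (1S,2R,8aS)-2,5,5,8a-tetramethyl-1,2,3,5,6,7,8,8a-octahydronaphthalen-1-ol | C[C@@H]1CC=C2C(C)(C)CCC[C@]2(C)[C@H]1O
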